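**Plan**
- Retrosynthesis: the six hydroxyls are unmasked last (four aryl benzyl ethers, two aryl benzyl carbonates), and before that the C4 carbonyl of ring C is taken back to a CH2 group.
- Ring C is then opened at O1–C2 and C3–C4. These bonds lie on either side of C2–C3, whose aryl groups (ring B on C2, ring E on C3) are trans, the geometry of an (E)-stilbene. The para-hydroxyl of ring B makes the future C3 the nucleophilic alkene carbon, so the partners are a ring A ortho-quinone methide and a 4-hydroxystilbene.
- The stilbene is cut at the ring E–vinyl bond (Heck coupling), and the flavone at C2–C3 and O1–C2 of its pyranone (aldol condensation, oxidative cyclisation).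
- Forward: the pyranone ring of the flavone is closed first, the stilbene is joined next, ring C is closed by the oxa-[4+2] step, then C4 is oxidised and one hydrogenolysis ends the route.
- Stereochemistry: C2 and C3 are both set in the cycloaddition, trans from the (E)-alkene and absolute sense from a chiral phosphoric acid. C2 is not touched afterwards, and C3, once alpha to the ketone, already has the more stable trans arrangement. The target is (2R,3S).

Key step: step 10

Assumption: which antipode of the phosphoric acid leads to the (2R,3S) chroman cannot be derived for this untested substrate pair, so (R)-TRIP is written and the sense of induction is to be fixed by one run with each antipode.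

Step 1
Reactants: 1 2,4,6-trihydroxyacetophenone
Product: 2 1-[2,4-bis(benzyloxy)-6-hydroxyphenyl]ethanone
Conditions: BnBr (2.1 equiv), K2CO3, DMF, rt
Reagents that add atoms: benzyl bromide, BrCc1ccccc1
Why: Williamson etherification alkylates the two more acidic hydroxyls, while the third, hydrogen-bonded to the acetyl carbonyl, is the least nucleophilic and should stay free when the halide is limited to two equivalents.

Step 2
Reactants: 3 3-bromo-4-hydroxybenzaldehyde
Product: 4 3-bromo-4-(methoxymethoxy)benzaldehyde
Conditions: MOMCl, i-Pr2NEt, CH2Cl2, 0 °C to rt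
Reagents that add atoms: chloromethyl methyl ether, COCCl
Why: O-alkylation of the phenol to its methoxymethyl acetal gives a base-stable cap that keeps the aldehyde electrophilic in the aldol step and can later be removed by acid without touching benzyl ethers.

Step 3
Reactants: 2 1-[2,4-bis(benzyloxy)-6-hydroxyphenyl]ethanone; 4 3-bromo-4-(methoxymethoxy)benzaldehyde
Product: 5 (E)-1-[2,4-bis(benzyloxy)-6-hydroxyphenyl]-3-[3-bromo-4-(methoxymethoxy)phenyl]prop-2-en-1-one
Conditions: KOH (50% aq), EtOH/THF, rt
Reagents that add atoms: none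
Why: Claisen–Schmidt condensation of the methyl ketone enolate with the non-enolisable aldehyde, followed by dehydration, should give the conjugated (E)-enone, the thermodynamically preferred isomer.

Step 4
Reactants: 5 (E)-1-[2,4-bis(benzyloxy)-6-hydroxyphenyl]-3-[3-bromo-4-(methoxymethoxy)phenyl]prop-2-en-1-one
Product: 7 5,7-bis(benzyloxy)-2-(3-bromo-4-hydroxyphenyl)-4H-chromen-4-one, via methoxymethyl-protected bromoflavone 6 (not isolated)
Conditions: I2 (10 mol%), DMSO, 120 °C; then crude flavone, 3 M HCl, MeOH/THF, 50 °C
Reagents that add atoms: none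
Why: Iodine-mediated oxidative cyclisation of a 2'-hydroxychalcone (oxa-Michael closure, alpha-iodination, loss of HI, DMSO as terminal oxidant) closes the pyranone ring, and acid-catalysed acetal exchange with methanol then frees the ring E phenol while the aryl benzyl ethers stay.

Step 5
Reactants: 7 5,7-bis(benzyloxy)-2-(3-bromo-4-hydroxyphenyl)-4H-chromen-4-one
Product: 8 benzyl 4-[5,7-bis(benzyloxy)-4-oxo-4H-chromen-2-yl]-2-bromophenyl carbonate
Conditions: CbzCl, Et3N, DMAP (cat.), CH2Cl2, 0 °C
Reagents that add atoms: benzyl chloroformate, O=C(Cl)OCc1ccccc1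
Why: Acylation of the phenol with a chloroformate gives the aryl benzyl carbonate, which withdraws electron density from ring E for the key step and later falls together with the benzyl ethers.

Step 6
Reactants: 8 benzyl 4-[5,7-bis(benzyloxy)-4-oxo-4H-chromen-2-yl]-2-bromophenyl carbonate; 9 tert-butyldimethyl(4-vinylphenoxy)silane
Product: 10 benzyl 4-[5,7-bis(benzyloxy)-4-oxo-4H-chromen-2-yl]-2-[(E)-2-(4-{[tert-butyl(dimethyl)silyl]oxy}phenyl)ethenyl]phenyl carbonate
Conditions: Pd[P(t-Bu)3]2 (3 mol%), Cy2NMe, 1,4-dioxane, rt to 50 °C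
Reagents that add atoms: none
Why: Mizoroki–Heck coupling (oxidative addition of the aryl bromide to zerovalent palladium, syn insertion of the styrene, syn beta-hydride elimination) should give the (E)-stilbene, and the bulky trialkylphosphine permits a temperature and a hindered amine base mild enough for the aryl carbonate and the silyl ether.

Step 7
Reactants: 10 benzyl 4-[5,7-bis(benzyloxy)-4-oxo-4H-chromen-2-yl]-2-[(E)-2-(4-{[tert-butyl(dimethyl)silyl]oxy}phenyl)ethenyl]phenyl carbonate
Product: 11 benzyl 4-[5,7-bis(benzyloxy)-4-oxo-4H-chromen-2-yl]-2-[(E)-2-(4-hydroxyphenyl)ethenyl]phenyl carbonate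
Conditions: KHF2, MeOH/THF, rt, exclusion of light
Reagents that add atoms: none
Why: Fluoride-induced cleavage of the phenolic silyl ether under nearly neutral conditions frees the ring B phenol without transesterifying the carbonate or isomerising the alkene.

Step 8
Reactants: 12 2,4,6-trihydroxybenzaldehyde
Product: 13 2,4-bis(benzyloxy)-6-hydroxybenzaldehyde
Conditions: BnBr (2.05 equiv), K2CO3, DMF, 0 °C to rt
Reagents that add atoms: benzyl bromide, BrCc1ccccc1
Why: Williamson etherification with two equivalents of halide should stop at the dibenzyl ether because the remaining hydroxyl is chelated to the aldehyde carbonyl and is the least reactive.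

Step 9
Reactants: 13 2,4-bis(benzyloxy)-6-hydroxybenzaldehyde
Product: 14 3,5-bis(benzyloxy)-2-(hydroxymethyl)phenol
Conditions: NaBH4, THF/MeOH, −10 °C; pH 7 phosphate buffer work-up; used at once
Reagents that add atoms: none
Why: Borohydride reduction of the aldehyde gives the ortho-hydroxybenzyl alcohol, and low temperature with a neutral work-up should prevent premature ionisation of this electron-rich alcohol to the quinone methide and its over-reduction to the cresol.

Step 10
Reactants: 14 3,5-bis(benzyloxy)-2-(hydroxymethyl)phenol; 11 benzyl 4-[5,7-bis(benzyloxy)-4-oxo-4H-chromen-2-yl]-2-[(E)-2-(4-hydroxyphenyl)ethenyl]phenyl carbonate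
Product: 16 benzyl 4-[5,7-bis(benzyloxy)-4-oxo-4H-chromen-2-yl]-2-[(2R,3S)-5,7-bis(benzyloxy)-2-(4-hydroxyphenyl)-3,4-dihydro-2H-chromen-3-yl]phenyl carbonate, via ortho-quinone methide 15 (not isolated)
Conditions: (R)-TRIP [(R)-3,3'-bis(2,4,6-triisopropylphenyl)-1,1'-binaphthyl-2,2'-diyl hydrogen phosphate] (10 mol%), 4 Å molecular sieves, CH2Cl2, 0 °C to rt, 14 (2 equiv) added slowly
Reagents that add atoms: none
Why: Proposed new method: the phosphoric acid protonates and dehydrates the trioxygenated benzylic alcohol 14 to the ortho-quinone methide 15 and then holds the methide oxygen (through P–OH) and the ring B hydroxyl of 11 (through P=O) in one hydrogen-bonded assembly, in which C3, vinylogous to that hydroxyl, attacks the unsubstituted methide carbon C4 and O1 then bonds to the para-quinone-methide-like C2. The closest known reaction type is the chiral phosphoric acid catalysed inverse-demand oxa-[4+2] cycloaddition of ortho-quinone methides, made from ortho-hydroxybenzyl alcohols, with ortho- or para-hydroxystyrenes; new here is a 1,2-diaryl alkene combined with a methide carbon that bears no substituent. Ring C closes by the [4+2] cycloaddition itself, and in the stepwise limit the second bond forms by 6-exo-trig attack of the ring A phenoxide oxygen on C2. C2 and C3 are set together: their trans relation is copied from the (E)-alkene by suprafacial addition and is also the diequatorial, more stable arrangement should O1–C2 close late, while the absolute configuration comes from the binaphthyl phosphate, which shields one face of the hydrogen-bonded alkene. The step needs C3, not C2, to bond to C4, and the free para-hydroxyl of ring B is the only donor able to push electrons through the alkene, because the ring E oxygen is tied up as a carbonate and ring E carries the electron-poor chromone. Slow addition of 14 keeps the methide concentration low so that its self-condensation should not outrun the cycloaddition.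

Step 11
Reactants: 16 benzyl 4-[5,7-bis(benzyloxy)-4-oxo-4H-chromen-2-yl]-2-[(2R,3S)-5,7-bis(benzyloxy)-2-(4-hydroxyphenyl)-3,4-dihydro-2H-chromen-3-yl]phenyl carbonate
Product: 17 benzyl 4-[(2R,3S)-5,7-bis(benzyloxy)-3-{5-[5,7-bis(benzyloxy)-4-oxo-4H-chromen-2-yl]-2-[(benzyloxycarbonyl)oxy]phenyl}-3,4-dihydro-2H-chromen-2-yl]phenyl carbonate
Conditions: CbzCl, pyridine, CH2Cl2, 0 °C
Reagents that add atoms: benzyl chloroformate, O=C(Cl)OCc1ccccc1
Why: Acylation of the ring B phenol to its benzyl carbonate removes the para-hydroxybenzyl ether character of C2, so that neither acid nor DDQ should open ring C or oxidise at C2 through a para-quinone methide.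

Step 12
Reactants: 17 bis(benzyl carbonate) chroman
Product: 18 benzyl 4-[(2R,3R)-5,7-bis(benzyloxy)-3-{5-[5,7-bis(benzyloxy)-4-oxo-4H-chromen-2-yl]-2-[(benzyloxycarbonyl)oxy]phenyl}-4-hydroxy-3,4-dihydro-2H-chromen-2-yl]phenyl carbonate (2,3-trans, both C4 epimers, hydroxyl trans to ring E expected to prevail)
Conditions: DDQ (1.5 equiv), CH2Cl2/H2O (10:1), 0 °C to rt
Reagents that add atoms: water, O
Why: Benzylic oxidation by hydride abstraction, known for 5,7-dialkoxyflavans, should occur at C4 because the resulting cation is ortho or para to all three ring A oxygens, water captures it, and the C2–H next to the acylated ring B and the benzyl ethers are far less prone to hydride loss.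

Step 13
Reactants: 18 chroman-4-ol
Product: 19 benzyl 4-[(2R,3S)-5,7-bis(benzyloxy)-3-{5-[5,7-bis(benzyloxy)-4-oxo-4H-chromen-2-yl]-2-[(benzyloxycarbonyl)oxy]phenyl}-4-oxo-3,4-dihydro-2H-chromen-2-yl]phenyl carbonate
Conditions: Dess–Martin periodinane, NaHCO3, CH2Cl2, 0 °C to rt
Reagents that add atoms: none
Why: Dess–Martin oxidation of the secondary benzylic alcohol under buffered conditions gives the ketone from either C4 epimer, C2 is not involved, and C3, now enolisable, already holds the thermodynamically preferred 2,3-trans arrangement.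

Step 14
Reactants: 19 fully protected flavanone
Product: 20 (2R,3S)-3-[5-(5,7-dihydroxy-4-oxo-4H-chromen-2-yl)-2-hydroxyphenyl]-5,7-dihydroxy-2-(4-hydroxyphenyl)-2,3-dihydro-4H-chromen-4-one
Conditions: H2 (1 atm), Pd/C (10 wt% Pd), EtOAc/MeOH, rt
Reagents that add atoms: none
Why: Catalytic hydrogenolysis cleaves the four aryl benzyl ethers and both benzyl carbonates (the latter with loss of CO2) under neutral conditions that should neither epimerise C2 or C3 nor reduce the chromone double bond or the aryl ketone.

**Compound list**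
1 | 2,4,6-trihydroxyacetophenone | CC(=O)c1c(O)cc(O)cc1O | starting material
2 | 1-[2,4-bis(benzyloxy)-6-hydroxyphenyl]ethanone | CC(=O)c1c(O)cc(OCc2ccccc2)cc1OCc1ccccc1 | intermediate
3 | 3-bromo-4-hydroxybenzaldehyde | O=Cc1ccc(O)c(Br)c1 | starting material
4 | 3-bromo-4-(methoxymethoxy)benzaldehyde | COCOc1ccc(C=O)cc1Br | intermediate
5 | (E)-1-[2,4-bis(benzyloxy)-6-hydroxyphenyl]-3-[3-bromo-4-(methoxymethoxy)phenyl]prop-2-en-1-one | COCOc1ccc(/C=C/C(=O)c2c(O)cc(OCc3ccccc3)cc2OCc2ccccc2)cc1Br | intermediate
6 | 5,7-bis(benzyloxy)-2-[3-bromo-4-(methoxymethoxy)phenyl]-4H-chromen-4-one | COCOc1ccc(-c2cc(=O)c3c(OCc4ccccc4)cc(OCc4ccccc4)cc3o2)cc1Br | intermediate (not isolated)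
7 | 5,7-bis(benzyloxy)-2-(3-bromo-4-hydroxyphenyl)-4H-chromen-4-one | Oc1ccc(-c2cc(=O)c3c(OCc4ccccc4)cc(OCc4ccccc4)cc3o2)cc1Br | intermediate
8 | benzyl 4-[5,7-bis(benzyloxy)-4-oxo-4H-chromen-2-yl]-2-bromophenyl carbonate | O=C(OCc1ccccc1)Oc1ccc(-c2cc(=O)c3c(OCc4ccccc4)cc(OCc4ccccc4)cc3o2)cc1Br | intermediate
9 | tert-butyldimethyl(4-vinylphenoxy)silane | C=Cc1ccc(O[Si](C)(C)C(C)(C)C)cc1 | starting material
10 | (E)-stilbene with ring B silyl ether and ring E benzyl carbonate | CC(C)(C)[Si](C)(C)Oc1ccc(/C=C/c2cc(-c3cc(=O)c4c(OCc5ccccc5)cc(OCc5ccccc5)cc4o3)ccc2OC(=O)OCc2ccccc2)cc1 | intermediate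
11 | (E)-stilbene with free ring B phenol and ring E benzyl carbonate | Oc1ccc(/C=C/c2cc(-c3cc(=O)c4c(OCc5ccccc5)cc(OCc5ccccc5)cc4o3)ccc2OC(=O)OCc2ccccc2)cc1 | intermediate
12 | 2,4,6-trihydroxybenzaldehyde | O=Cc1c(O)cc(O)cc1O | starting material
13 | 2,4-bis(benzyloxy)-6-hydroxybenzaldehyde | O=Cc1c(O)cc(OCc2ccccc2)cc1OCc1ccccc1 | intermediate
14 | 3,5-bis(benzyloxy)-2-(hydroxymethyl)phenol | OCc1c(O)cc(OCc2ccccc2)cc1OCc1ccccc1 | intermediate
15 | 3,5-bis(benzyloxy)-6-methylidenecyclohexa-2,4-dien-1-one (ortho-quinone methide) | C=C1C(=O)C=C(OCc2ccccc2)C=C1OCc1ccccc1 | intermediate (not isolated)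
16 | (2R,3S)-2,3-trans chroman, C4 = CH2, free ring B phenol | C1c2c(OCc3ccccc3)cc(OCc3ccccc3)cc2O[C@@H](c2ccc(O)cc2)[C@@H]1c1cc(-c2cc(=O)c3c(OCc4ccccc4)cc(OCc4ccccc4)cc3o2)ccc1OC(=O)OCc1ccccc1 | intermediate
17 | (2R,3S)-chroman with benzyl carbonates on ring B and ring E | C1c2c(OCc3ccccc3)cc(OCc3ccccc3)cc2O[C@@H](c2ccc(OC(=O)OCc3ccccc3)cc2)[C@@H]1c1cc(-c2cc(=O)c3c(OCc4ccccc4)cc(OCc4ccccc4)cc3o2)ccc1OC(=O)OCc1ccccc1 | intermediate
18 | (2R,3R)-chroman-4-ol of 17, 2,3-trans, C4 epimers | OC1c2c(OCc3ccccc3)cc(OCc3ccccc3)cc2O[C@@H](c2ccc(OC(=O)OCc3ccccc3)cc2)[C@@H]1c1cc(-c2cc(=O)c3c(OCc4ccccc4)cc(OCc4ccccc4)cc3o2)ccc1OC(=O)OCc1ccccc1 | intermediate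
19 | (2R,3S)-chroman-4-one, fully protected | O=C1c2c(OCc3ccccc3)cc(OCc3ccccc3)cc2O[C@@H](c2ccc(OC(=O)OCc3ccccc3)cc2)[C@@H]1c1cc(-c2cc(=O)c3c(OCc4ccccc4)cc(OCc4ccccc4)cc3o2)ccc1OC(=O)OCc1ccccc1 | intermediate
20 | (2R,3S)-3-[5-(5,7-dihydroxy-4-oxo-4H-chromen-2-yl)-2-hydroxyphenyl]-5,7-dihydroxy-2-(4-hydroxyphenyl)-2,3-dihydro-4H-chromen-4-one (CNP0324936.1) | O=C1c2c(O)cc(O)cc2O[C@@H](c2ccc(O)cc2)[C@@H]1c1cc(-c2cc(=O)c3c(O)cc(O)cc3o2)ccc1O | target

**Step count**
Total: 14 steps. Longest linear sequence: 11 steps (steps 2 to 7 and 10 to 14, from 3-bromo-4-hydroxybenzaldehyde).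

**Steps most likely to fail**

Step 10 (new method). Self-condensation of the unsubstituted quinone methide may outrun its addition to the hindered 1,2-diaryl alkene, and facial discrimination may be weak because the methide carbon offers the catalyst no substituent to grip. The fallback gives up catalyst control and uses known chemistry. It sets out from 11 and 14, which are heated together in toluene at 110 °C without acid. Thermal dehydration of an ortho-hydroxybenzyl alcohol to its quinone methide and hetero-Diels–Alder trapping by an electron-rich styrene-type alkene are established. This should give the racemic 2,3-trans chroman F1, the trans relation again coming from the (E)-alkene. The enantiomers are then separated by preparative HPLC on a chiral stationary phase such as cellulose tris(3,5-dimethylphenylcarbamate). The (2R,3S) enantiomer is 16, where the route is rejoined.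

Step 12. The C4 cation may lose the C3 proton instead of capturing water, and the resulting alkene can be oxidised further by DDQ to a benzopyrylium salt, which would erase C2. The fallback makes elimination the planned course and sets out from 17. One equivalent of DDQ in dry 1,4-dioxane should give the 2H-chromene F2, a dehydrogenation known for 3-arylchromans, with C2 untouched. Hydroboration with BH3·SMe2 in THF at 0 °C and oxidation with NaBO3·4H2O should add H and OH syn from the face opposite ring B, boron going to the less substituted C4, to give the 2,3-cis chroman-4-ol F3. Dess–Martin oxidation then gives the 2,3-cis ketone F4. Brief equilibration of C3 with a catalytic tertiary amine in CH2Cl2 should turn it into the more stable trans ketone, which is 19, where the route is rejoined.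

Step 14. Over-reduction is the concern: hydrogenolytic opening of the benzylic C2–O1 bond once the ring B phenol is free, saturation of the chromone double bond, or stalling at the chelated 5-O-benzyl groups. The fallback replaces reduction by Lewis acid dealkylation and sets out from 19. BCl3 with pentamethylbenzene as cation scavenger in CH2Cl2 at −78 °C cleaves aryl benzyl ethers and the O–benzyl bond of the carbonates, whose carbonic half-esters lose CO2 on aqueous work-up. This arrives directly at 20, and no compound outside the list is made (F0).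

**Further compounds**
F1 | step 10 | racemic 2,3-trans chroman (16 together with its (2S,3R) enantiomer) | C1c2c(OCc3ccccc3)cc(OCc3ccccc3)cc2O[C@@H](c2ccc(O)cc2)[C@@H]1c1cc(-c2cc(=O)c3c(OCc4ccccc4)cc(OCc4ccccc4)cc3o2)ccc1OC(=O)OCc1ccccc1.C1c2c(OCc3ccccc3)cc(OCc3ccccc3)cc2O[C@H](c2ccc(O)cc2)[C@H]1c1cc(-c2cc(=O)c3c(OCc4ccccc4)cc(OCc4ccccc4)cc3o2)ccc1OC(=O)OCc1ccccc1
F2 | step 12 | 2H-chromene from 17 by loss of H3 and H4 (C3=C4 double bond, C2 arrangement unchanged, ring B and ring E benzyl carbonates) | C1c2c(OCc3ccccc3)cc(OCc3ccccc3)cc2O[C@@H](c2ccc(OC(=O)OCc3ccccc3)cc2)C=1c1cc(-c2cc(=O)c3c(OCc4ccccc4)cc(OCc4ccccc4)cc3o2)ccc1OC(=O)OCc1ccccc1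
F3 | step 12 | (2R,3S,4S)-2,3-cis-3,4-trans chroman-4-ol (ring E cis to ring B, hydroxyl trans to ring E) | O[C@@H]1c2c(OCc3ccccc3)cc(OCc3ccccc3)cc2O[C@@H](c2ccc(OC(=O)OCc3ccccc3)cc2)[C@H]1c1cc(-c2cc(=O)c3c(OCc4ccccc4)cc(OCc4ccccc4)cc3o2)ccc1OC(=O)OCc1ccccc1
F4 | step 12 | (2R,3R)-2,3-cis chroman-4-one (C3 epimer of 19) | O=C1c2c(OCc3ccccc3)cc(OCc3ccccc3)cc2O[C@@H](c2ccc(OC(=O)OCc3ccccc3)cc2)[C@H]1c1cc(-c2cc(=O)c3c(OCc4ccccc4)cc(OCc4ccccc4)cc3o2)ccc1OC(=O)OCc1ccccc1
F0 | step 14 | none | none
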